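**Plan**
1. Numbering: the core is numbered as an octahydronaphthalene. C1 carries the acrylic acid, C2 the acyloxy group, C4 the exocyclic methylene and C7 the hydroxymethyl; ring B is C1–C4/C4a/C8a and the second ring is C4a/C5–C8/C8a.
2. Cuts: first the C2–O ester bond (acid 26), then C8–C8a and C5–C4a of the second ring in one Diels–Alder step. C4=CH2 is read as a masked ketone, which makes C4a=C8a of ring B an enone dienophile (4).
3. The C7=C8 alkene lies one bond away from where a [4+2] leaves it. Diene 8 therefore carries silicon at C8; protodesilylation of the allylsilane shifts the alkene and removes the helper.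
4. Forward order: ring B by amine-catalysed Michael/aldol (step 1); the second ring is closed last by the cycloaddition (step 5); then the C2 oxygen via enone, allylic alcohol and directed epoxide; two methylenations; ester coupling; deprotection.
5. Stereochemistry: C1 from the organocatalyst; C8a anti to the C1 side chain in the cycloaddition; C4a by equilibration to the trans fusion; C2 from hydroxyl-directed epoxidation; the side-chain carbinol from malic acid-derived 22.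

Key step: step 5

Remark: the (R)-configured amine catalyst is assumed to give the (R)-aldehyde 3 by the usual enamine shielding model, and the silyl-bearing carbon C8 of 9 is left undefined because both epimers converge on 11.

Step 1
Reactants: 1 methyl 4-oxobutanoate; 2 but-3-en-2-one
Product: 4 methyl 2-[(1R)-4-oxocyclohex-2-en-1-yl]acetate, via keto-aldehyde 3 (not isolated)
Conditions: (R)-α,α-diphenylprolinol trimethylsilyl ether (10 mol%), 4-nitrophenol (20 mol%), CH2Cl2, 0 °C; then TsOH·H2O (20 mol%), toluene, 60 °C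
Reagents that add atoms: none
Why: Enamine Michael addition of the aldehyde to the enone, with one enamine face shielded by the diaryl(silyloxy)methyl group, should set C1, and the acid-mediated intramolecular aldol condensation (Robinson-type) should then close ring B without touching this γ-stereocentre.

Step 2
Reactants: 5 3-(trimethylsilyl)prop-2-yn-1-ol
Product: 6 tert-butyl(diphenyl){[3-(trimethylsilyl)prop-2-yn-1-yl]oxy}silane
Conditions: t-BuPh2SiCl, imidazole, CH2Cl2, rt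
Reagents that add atoms: tert-butyl(chloro)diphenylsilane, CC(C)(C)[Si](Cl)(c1ccccc1)c1ccccc1
Why: Routine silylation of a primary alcohol; the bulky silyl ether is chosen because it should survive the Lewis and Brønsted acids of steps 5 and 6.

Step 3
Reactants: 6 tert-butyl(diphenyl){[3-(trimethylsilyl)prop-2-yn-1-yl]oxy}silane
Product: 7 tert-butyl(diphenyl){[(2E)-2-(tributylstannyl)-3-(trimethylsilyl)prop-2-en-1-yl]oxy}silane
Conditions: Bu3SnH, PdCl2(PPh3)2 (2 mol%), THF, rt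
Reagents that add atoms: tributyltin hydride, CCCC[SnH](CCCC)CCCC
Why: Palladium-catalysed syn-hydrostannation should put tin on the carbon next to the oxygenated CH2 (directing effect of the propargylic oxygen, reinforced by the bulk of Me3Si at the other terminus), so that H and Sn end cis.

Step 4
Reactants: 7 tert-butyl(diphenyl){[(2E)-2-(tributylstannyl)-3-(trimethylsilyl)prop-2-en-1-yl]oxy}silane
Product: 8 [(1Z)-2-({[tert-butyl(diphenyl)silyl]oxy}methyl)buta-1,3-dien-1-yl](trimethyl)silane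
Conditions: CH2=CHBr, Pd(PPh3)4 (5 mol%), CuI (10 mol%), DMF, 50 °C
Reagents that add atoms: bromoethene, C=CBr
Why: Stille coupling proceeds with retention at the alkenyl–tin carbon, so the new vinyl group should end trans to Me3Si, the geometry in which silicon sits "outside" the s-cis diene.

Step 5
Reactants: 4 methyl 2-[(1R)-4-oxocyclohex-2-en-1-yl]acetate; 8 [(1Z)-2-({[tert-butyl(diphenyl)silyl]oxy}methyl)buta-1,3-dien-1-yl](trimethyl)silane
Product: 9 methyl 2-[(1R,4aR,8aR)-7-({[tert-butyl(diphenyl)silyl]oxy}methyl)-4-oxo-8-(trimethylsilyl)-1,2,3,4,4a,5,8,8a-octahydronaphthalen-1-yl]acetate (cis-fused; either epimer at C8)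
Conditions: EtAlCl2 (2.2 equiv), 8 (2 equiv), toluene, −20 °C → rt
Reagents that add atoms: none
Why: The Lewis acid-complexed enone C4a=C8a of 4 and diene 8 should combine in a concerted, asynchronous Diels–Alder [4+2] cycloaddition; the closest known reactions are the aluminium Lewis acid-promoted cycloadditions of 4-substituted cyclohex-2-enones with 2-substituted butadienes and the use of 1-silyl dienes as allylsilane precursors. The six-membered carbocycle C4a–C5–C6–C7–C8–C8a is closed by suprafacial formation of C8–C8a and C5–C4a in one step. C8a is set by approach of the diene to the enone face anti to the CH2CO2Me group at C1; C4a follows from the suprafacial addition (cis fusion, corrected in step 6), and the configuration at silyl-bearing C8 is not needed. The step needs regioselectivity, C8 bonding to the β-carbon C8a: the 2-silyloxymethyl group puts the largest diene HOMO coefficient on the adjacent terminus C8 ("para" orientation to the carbonyl), while a terminal silyl group directs only weakly. The E-type placement of silicon keeps the s-cis conformer accessible, and 4 has no β-leaving group, so it should tolerate the Lewis acid.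

Step 6
Reactants: 9 methyl 2-[(1R,4aR,8aR)-7-({[tert-butyl(diphenyl)silyl]oxy}methyl)-4-oxo-8-(trimethylsilyl)-1,2,3,4,4a,5,8,8a-octahydronaphthalen-1-yl]acetate
Product: 11 methyl 2-[(1R,4aS,8aS)-7-({[tert-butyl(diphenyl)silyl]oxy}methyl)-4-oxo-1,2,3,4,4a,5,6,8a-octahydronaphthalen-1-yl]acetate, via cis-fused ketone 10 (not isolated)
Conditions: TsOH·H2O (1.1 equiv), CH2Cl2, 0 °C → rt; then NaOMe (0.3 equiv), MeOH, rt
Reagents that add atoms: none
Why: Protodesilylation of the allylsilane (protonation at C6, loss of silicon from the β-silyl cation, SE2′) should move the alkene to C7=C8, and methoxide should then equilibrate C4a next to the ketone to the more stable trans-fused decalone.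

Step 7
Reactants: 11 methyl 2-[(1R,4aS,8aS)-7-({[tert-butyl(diphenyl)silyl]oxy}methyl)-4-oxo-1,2,3,4,4a,5,6,8a-octahydronaphthalen-1-yl]acetate
Product: 13 methyl 2-[(1S,4aS,8aS)-7-({[tert-butyl(diphenyl)silyl]oxy}methyl)-4-oxo-1,4,4a,5,6,8a-hexahydronaphthalen-1-yl]acetate, via silyl enol ether 12 (not isolated)
Conditions: LiN(i-Pr)2, Me3SiCl, THF, −78 °C; then Pd(OAc)2 (1.05 equiv), MeCN, rt
Reagents that add atoms: chlorotrimethylsilane, C[Si](C)(C)Cl (its Me3Si group is in 12 only)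
Why: Kinetic deprotonation should take the C3 methylene rather than the C4a methine (and the ketone rather than the ester), and Saegusa–Ito dehydrogenation of that enol ether gives the C2=C3 enone.

Step 8
Reactants: 13 methyl 2-[(1S,4aS,8aS)-7-({[tert-butyl(diphenyl)silyl]oxy}methyl)-4-oxo-1,4,4a,5,6,8a-hexahydronaphthalen-1-yl]acetate
Product: 14 methyl 2-[(1S,4S,4aS,8aS)-7-({[tert-butyl(diphenyl)silyl]oxy}methyl)-4-hydroxy-1,4,4a,5,6,8a-hexahydronaphthalen-1-yl]acetate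
Conditions: NaBH4, CeCl3·7H2O, MeOH, −78 °C
Reagents that add atoms: none
Why: Luche 1,2-reduction with axial hydride delivery to the trans-fused enone should give the pseudo-equatorial C4 alcohol, on the same face as C8.

Step 9
Reactants: 14 methyl 2-[(1S,4S,4aS,8aS)-7-({[tert-butyl(diphenyl)silyl]oxy}methyl)-4-hydroxy-1,4,4a,5,6,8a-hexahydronaphthalen-1-yl]acetate
Product: 15 methyl 2-[(1R,2S,3R,4R,4aS,8aS)-7-({[tert-butyl(diphenyl)silyl]oxy}methyl)-2,3-epoxy-4-hydroxy-1,2,3,4,4a,5,6,8a-octahydronaphthalen-1-yl]acetate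
Conditions: VO(acac)2 (5 mol%), t-BuOOH, CH2Cl2, 0 °C → rt
Reagents that add atoms: tert-butyl hydroperoxide, CC(C)(C)OO
Why: Vanadium-catalysed hydroxyl-directed epoxidation should deliver oxygen to C2=C3 syn to the C4 hydroxyl, which places the C2 oxygen cis to C8 and trans to the C1 side chain, and should leave the C7=C8 alkene (no free allylic hydroxyl) untouched.

Step 10
Reactants: 15 methyl 2-[(1R,2S,3R,4R,4aS,8aS)-7-({[tert-butyl(diphenyl)silyl]oxy}methyl)-2,3-epoxy-4-hydroxy-1,2,3,4,4a,5,6,8a-octahydronaphthalen-1-yl]acetate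
Product: 16 methyl 2-[(1R,2S,3S,4aS,8aR)-7-({[tert-butyl(diphenyl)silyl]oxy}methyl)-2,3-epoxy-4-oxo-1,2,3,4,4a,5,6,8a-octahydronaphthalen-1-yl]acetate
Conditions: Dess–Martin periodinane, NaHCO3, CH2Cl2, rt
Reagents that add atoms: none
Why: Buffered Dess–Martin oxidation converts the secondary alcohol into the α,β-epoxy ketone without opening the epoxide or epimerising C4a.

Step 11
Reactants: 16 methyl 2-[(1R,2S,3S,4aS,8aR)-7-({[tert-butyl(diphenyl)silyl]oxy}methyl)-2,3-epoxy-4-oxo-1,2,3,4,4a,5,6,8a-octahydronaphthalen-1-yl]acetate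
Product: 17 methyl 2-[(1R,2S,3R,4aS,8aS)-7-({[tert-butyl(diphenyl)silyl]oxy}methyl)-2,3-epoxy-4-methylidene-1,2,3,4,4a,5,6,8a-octahydronaphthalen-1-yl]acetate
Conditions: Ph3PCH3Br, KOt-Bu, THF, 0 °C → rt
Reagents that add atoms: methyltriphenylphosphonium bromide, C[P+](c1ccccc1)(c1ccccc1)c1ccccc1.[Br-]
Why: Wittig methylenation of the ketone installs the C4 exocyclic methylene (the ester is inert to the non-stabilised ylide at this temperature) and turns the epoxy ketone into a vinyl epoxide.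

Step 12
Reactants: 17 methyl 2-[(1R,2S,3R,4aS,8aS)-7-({[tert-butyl(diphenyl)silyl]oxy}methyl)-2,3-epoxy-4-methylidene-1,2,3,4,4a,5,6,8a-octahydronaphthalen-1-yl]acetate
Product: 20 methyl 2-[(1S,2S,3R,4aS,8aS)-7-({[tert-butyl(diphenyl)silyl]oxy}methyl)-2,3-epoxy-4-methylidene-1,2,3,4,4a,5,6,8a-octahydronaphthalen-1-yl]prop-2-enoate, via Mannich base 18 (not isolated), via methiodide 19 (not isolated)
Conditions: LiN(i-Pr)2, THF, −78 °C; Me2N=CH2 I (iminium iodide), −78 → 0 °C; then MeI, MeOH, rt; then DBU, CH2Cl2, rt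
Reagents that add atoms: N,N-dimethylmethyleneiminium iodide, C[N+](C)=C.[I-]; iodomethane, CI (in 19 only)
Why: Mannich reaction of the ester enolate with the iminium salt, quaternisation and E1cB elimination (α-methylenation) should convert CH2CO2Me into the acrylate, the epoxide and alkenes being inert to the hindered amide base at −78 °C.

Step 13
Reactants: 20 methyl 2-[(1S,2S,3R,4aS,8aS)-7-({[tert-butyl(diphenyl)silyl]oxy}methyl)-2,3-epoxy-4-methylidene-1,2,3,4,4a,5,6,8a-octahydronaphthalen-1-yl]prop-2-enoate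
Product: 21 methyl 2-[(1S,2R,4aS,8aS)-7-({[tert-butyl(diphenyl)silyl]oxy}methyl)-2-hydroxy-4-methylidene-1,2,3,4,4a,5,6,8a-octahydronaphthalen-1-yl]prop-2-enoate
Conditions: Pd2(dba)3·CHCl3 (2.5 mol%), PBu3 (10 mol%), HCO2H, Et3N, 1,4-dioxane, rt
Reagents that add atoms: none
Why: In this palladium-catalysed formate hydrogenolysis of an alkenyl oxirane, zerovalent palladium ionises the allylic C3–O bond and hydride should be delivered to the more substituted allyl terminus C3, which keeps the exocyclic alkene and leaves the C2–O bond, so the equatorial C2 alcohol is retained.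

Step 14
Reactants: 22 methyl 2-[(4S)-2,2-dimethyl-1,3-dioxolan-4-yl]acetate
Product: 25 methyl 2-[(4S)-2,2-dimethyl-1,3-dioxolan-4-yl]prop-2-enoate, via Mannich base 23 (not isolated), via methiodide 24 (not isolated)
Conditions: LiN(i-Pr)2, THF, −78 °C; Me2N=CH2 I (iminium iodide), −78 → 0 °C; then MeI, MeOH, rt; then DBU, CH2Cl2, rt
Reagents that add atoms: N,N-dimethylmethyleneiminium iodide, C[N+](C)=C.[I-]; iodomethane, CI (in 24 only)
Why: The same Mannich α-methylenation; at −78 °C β-elimination of the dioxolane oxygen from the enolate should be slow, and the carbinol stereocentre, which comes from malic acid, is not touched.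

Step 15
Reactants: 25 methyl 2-[(4S)-2,2-dimethyl-1,3-dioxolan-4-yl]prop-2-enoate
Product: 26 2-[(4S)-2,2-dimethyl-1,3-dioxolan-4-yl]prop-2-enoic acid
Conditions: LiOH·H2O, THF/H2O, 0 °C; then 1 M HCl to pH 3, 0 °C
Reagents that add atoms: lithium hydroxide monohydrate, [Li+].[OH-].O
Why: Saponification of the methyl ester; brief cold acidification should spare the acetonide.

Step 16
Reactants: 21 methyl 2-[(1S,2R,4aS,8aS)-7-({[tert-butyl(diphenyl)silyl]oxy}methyl)-2-hydroxy-4-methylidene-1,2,3,4,4a,5,6,8a-octahydronaphthalen-1-yl]prop-2-enoate; 26 2-[(4S)-2,2-dimethyl-1,3-dioxolan-4-yl]prop-2-enoic acid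
Product: 28 methyl 2-[(1S,2R,4aS,8aS)-7-({[tert-butyl(diphenyl)silyl]oxy}methyl)-2-({2-[(4S)-2,2-dimethyl-1,3-dioxolan-4-yl]prop-2-enoyl}oxy)-4-methylidene-1,2,3,4,4a,5,6,8a-octahydronaphthalen-1-yl]prop-2-enoate, via mixed anhydride 27 (not isolated)
Conditions: 26, 2,4,6-trichlorobenzoyl chloride, Et3N, THF, rt; then 21, DMAP, toluene, rt
Reagents that add atoms: 2,4,6-trichlorobenzoyl chloride, O=C(Cl)c1c(Cl)cc(Cl)cc1Cl (in 27 only)
Why: Yamaguchi esterification, in which DMAP transfers the less hindered acyl group of the mixed anhydride to the equatorial secondary alcohol; no stereocentre is involved.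

Step 17
Reactants: 28 methyl 2-[(1S,2R,4aS,8aS)-7-({[tert-butyl(diphenyl)silyl]oxy}methyl)-2-({2-[(4S)-2,2-dimethyl-1,3-dioxolan-4-yl]prop-2-enoyl}oxy)-4-methylidene-1,2,3,4,4a,5,6,8a-octahydronaphthalen-1-yl]prop-2-enoate
Product: 29 2-[(1S,2R,4aS,8aS)-7-({[tert-butyl(diphenyl)silyl]oxy}methyl)-2-({2-[(4S)-2,2-dimethyl-1,3-dioxolan-4-yl]prop-2-enoyl}oxy)-4-methylidene-1,2,3,4,4a,5,6,8a-octahydronaphthalen-1-yl]prop-2-enoic acid
Conditions: Me3SnOH (6 equiv), ClCH2CH2Cl, 80 °C; then 1 M HCl wash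
Reagents that add atoms: trimethyltin hydroxide, C[Sn](C)(C)O
Why: Trimethyltin hydroxide-mediated ester hydrolysis under near-neutral conditions should cleave the unhindered methyl ester in preference to the secondary alkyl ester at C2.

Step 18
Reactants: 29 2-[(1S,2R,4aS,8aS)-7-({[tert-butyl(diphenyl)silyl]oxy}methyl)-2-({2-[(4S)-2,2-dimethyl-1,3-dioxolan-4-yl]prop-2-enoyl}oxy)-4-methylidene-1,2,3,4,4a,5,6,8a-octahydronaphthalen-1-yl]prop-2-enoic acid
Product: 31 2-[(1S,2R,4aS,8aS)-2-{[(3S)-3,4-dihydroxy-2-methylidenebutanoyl]oxy}-7-(hydroxymethyl)-4-methylidene-1,2,3,4,4a,5,6,8a-octahydronaphthalen-1-yl]prop-2-enoic acid, via desilylated acetonide 30 (not isolated)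
Conditions: Bu4NF, AcOH, THF, rt; then AcOH/H2O (4:1), 40 °C
Reagents that add atoms: none
Why: Buffered fluoride desilylation followed by mild aqueous-acid acetonide hydrolysis; these conditions should be too mild to isomerise the exocyclic alkene or ionise the allylic alcohol.

**Compound list**
1 | methyl 4-oxobutanoate | COC(=O)CCC=O | starting material
2 | but-3-en-2-one | CC(=O)C=C | starting material
3 | methyl (3R)-3-formyl-6-oxoheptanoate | COC(=O)C[C@@H](CCC(C)=O)C=O | intermediate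
4 | methyl 2-[(1R)-4-oxocyclohex-2-en-1-yl]acetate | COC(=O)C[C@@H]1C=CC(=O)CC1 | intermediate
5 | 3-(trimethylsilyl)prop-2-yn-1-ol | C[Si](C)(C)C#CCO | starting material
6 | tert-butyl(diphenyl){[3-(trimethylsilyl)prop-2-yn-1-yl]oxy}silane | C[Si](C)(C)C#CCO[Si](c1ccccc1)(c1ccccc1)C(C)(C)C | intermediate
7 | tert-butyl(diphenyl){[(2E)-2-(tributylstannyl)-3-(trimethylsilyl)prop-2-en-1-yl]oxy}silane | C[Si](C)(C)/C=C(/[Sn](CCCC)(CCCC)CCCC)CO[Si](c1ccccc1)(c1ccccc1)C(C)(C)C | intermediate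
8 | [(1Z)-2-({[tert-butyl(diphenyl)silyl]oxy}methyl)buta-1,3-dien-1-yl](trimethyl)silane | C[Si](C)(C)/C=C(/C=C)CO[Si](c1ccccc1)(c1ccccc1)C(C)(C)C | intermediate
9 | methyl 2-[(1R,4aR,8aR)-7-({[tert-butyl(diphenyl)silyl]oxy}methyl)-4-oxo-8-(trimethylsilyl)-1,2,3,4,4a,5,8,8a-octahydronaphthalen-1-yl]acetate (cis-fused, C8 undefined) | COC(=O)C[C@@H]1[C@H]2C([Si](C)(C)C)C(CO[Si](c3ccccc3)(c3ccccc3)C(C)(C)C)=CC[C@H]2C(=O)CC1 | intermediate
10 | methyl 2-[(1R,4aR,8aS)-7-({[tert-butyl(diphenyl)silyl]oxy}methyl)-4-oxo-1,2,3,4,4a,5,6,8a-octahydronaphthalen-1-yl]acetate (cis-fused) | COC(=O)C[C@@H]1[C@H]2C=C(CO[Si](c3ccccc3)(c3ccccc3)C(C)(C)C)CC[C@H]2C(=O)CC1 | intermediate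
11 | methyl 2-[(1R,4aS,8aS)-7-({[tert-butyl(diphenyl)silyl]oxy}methyl)-4-oxo-1,2,3,4,4a,5,6,8a-octahydronaphthalen-1-yl]acetate (trans-fused) | COC(=O)C[C@@H]1[C@H]2C=C(CO[Si](c3ccccc3)(c3ccccc3)C(C)(C)C)CC[C@@H]2C(=O)CC1 | intermediate
12 | methyl 2-[(1R,4aS,8aS)-7-({[tert-butyl(diphenyl)silyl]oxy}methyl)-4-(trimethylsilyloxy)-1,2,4a,5,6,8a-hexahydronaphthalen-1-yl]acetate | COC(=O)C[C@@H]1[C@H]2C=C(CO[Si](c3ccccc3)(c3ccccc3)C(C)(C)C)CC[C@@H]2C(O[Si](C)(C)C)=CC1 | intermediate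
13 | methyl 2-[(1S,4aS,8aS)-7-({[tert-butyl(diphenyl)silyl]oxy}methyl)-4-oxo-1,4,4a,5,6,8a-hexahydronaphthalen-1-yl]acetate | COC(=O)C[C@@H]1[C@H]2C=C(CO[Si](c3ccccc3)(c3ccccc3)C(C)(C)C)CC[C@@H]2C(=O)C=C1 | intermediate
14 | methyl 2-[(1S,4S,4aS,8aS)-7-({[tert-butyl(diphenyl)silyl]oxy}methyl)-4-hydroxy-1,4,4a,5,6,8a-hexahydronaphthalen-1-yl]acetate | COC(=O)C[C@@H]1[C@H]2C=C(CO[Si](c3ccccc3)(c3ccccc3)C(C)(C)C)CC[C@@H]2[C@@H](O)C=C1 | intermediate
15 | methyl 2-[(1R,2S,3R,4R,4aS,8aS)-7-({[tert-butyl(diphenyl)silyl]oxy}methyl)-2,3-epoxy-4-hydroxy-1,2,3,4,4a,5,6,8a-octahydronaphthalen-1-yl]acetate | COC(=O)C[C@@H]1[C@H]2C=C(CO[Si](c3ccccc3)(c3ccccc3)C(C)(C)C)CC[C@@H]2[C@@H](O)[C@H]4O[C@H]41 | intermediate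
16 | methyl 2-[(1R,2S,3S,4aS,8aR)-7-({[tert-butyl(diphenyl)silyl]oxy}methyl)-2,3-epoxy-4-oxo-1,2,3,4,4a,5,6,8a-octahydronaphthalen-1-yl]acetate | COC(=O)C[C@@H]1[C@H]2C=C(CO[Si](c3ccccc3)(c3ccccc3)C(C)(C)C)CC[C@@H]2C(=O)[C@H]4O[C@H]41 | intermediate
17 | methyl 2-[(1R,2S,3R,4aS,8aS)-7-({[tert-butyl(diphenyl)silyl]oxy}methyl)-2,3-epoxy-4-methylidene-1,2,3,4,4a,5,6,8a-octahydronaphthalen-1-yl]acetate | COC(=O)C[C@@H]1[C@H]2C=C(CO[Si](c3ccccc3)(c3ccccc3)C(C)(C)C)CC[C@@H]2C(=C)[C@H]4O[C@H]41 | intermediate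
18 | methyl 3-(dimethylamino)-2-[the (2S,3R,4aS,8aS) ring system of 17]propanoate (Mannich base, mixture at the new α-carbon) | CN(C)CC(C(=O)OC)[C@@H]1[C@H]2C=C(CO[Si](c3ccccc3)(c3ccccc3)C(C)(C)C)CC[C@@H]2C(=C)[C@H]4O[C@H]41 | intermediate
19 | trimethylammonium iodide (methiodide) of 18 | [I-].C[N+](C)(C)CC(C(=O)OC)[C@@H]1[C@H]2C=C(CO[Si](c3ccccc3)(c3ccccc3)C(C)(C)C)CC[C@@H]2C(=C)[C@H]4O[C@H]41 | intermediate
20 | methyl 2-[(1S,2S,3R,4aS,8aS)-7-({[tert-butyl(diphenyl)silyl]oxy}methyl)-2,3-epoxy-4-methylidene-1,2,3,4,4a,5,6,8a-octahydronaphthalen-1-yl]prop-2-enoate | C=C(C(=O)OC)[C@@H]1[C@H]2C=C(CO[Si](c3ccccc3)(c3ccccc3)C(C)(C)C)CC[C@@H]2C(=C)[C@H]4O[C@H]41 | intermediate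
21 | methyl 2-[(1S,2R,4aS,8aS)-7-({[tert-butyl(diphenyl)silyl]oxy}methyl)-2-hydroxy-4-methylidene-1,2,3,4,4a,5,6,8a-octahydronaphthalen-1-yl]prop-2-enoate | C=C(C(=O)OC)[C@@H]1[C@H]2C=C(CO[Si](c3ccccc3)(c3ccccc3)C(C)(C)C)CC[C@@H]2C(=C)C[C@H]1O | intermediate
22 | methyl 2-[(4S)-2,2-dimethyl-1,3-dioxolan-4-yl]acetate | COC(=O)C[C@H]1COC(C)(C)O1 | starting material
23 | methyl 3-(dimethylamino)-2-[(4S)-2,2-dimethyl-1,3-dioxolan-4-yl]propanoate (mixture at C2) | CN(C)CC(C(=O)OC)[C@H]1COC(C)(C)O1 | intermediate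
24 | trimethylammonium iodide (methiodide) of 23 | [I-].C[N+](C)(C)CC(C(=O)OC)[C@H]1COC(C)(C)O1 | intermediate
25 | methyl 2-[(4S)-2,2-dimethyl-1,3-dioxolan-4-yl]prop-2-enoate | C=C(C(=O)OC)[C@H]1COC(C)(C)O1 | intermediate
26 | 2-[(4S)-2,2-dimethyl-1,3-dioxolan-4-yl]prop-2-enoic acid | C=C(C(=O)O)[C@H]1COC(C)(C)O1 | intermediate
27 | 2-[(4S)-2,2-dimethyl-1,3-dioxolan-4-yl]prop-2-enoic 2,4,6-trichlorobenzoic anhydride | C=C(C(=O)OC(=O)c1c(Cl)cc(Cl)cc1Cl)[C@H]2COC(C)(C)O2 | intermediate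
28 | methyl 2-[(1S,2R,4aS,8aS)-7-({[tert-butyl(diphenyl)silyl]oxy}methyl)-2-({2-[(4S)-2,2-dimethyl-1,3-dioxolan-4-yl]prop-2-enoyl}oxy)-4-methylidene-1,2,3,4,4a,5,6,8a-octahydronaphthalen-1-yl]prop-2-enoate | C=C(C(=O)OC)[C@@H]1[C@H]2C=C(CO[Si](c3ccccc3)(c3ccccc3)C(C)(C)C)CC[C@@H]2C(=C)C[C@H]1OC(=O)C(=C)[C@H]4COC(C)(C)O4 | intermediate
29 | 2-[(1S,2R,4aS,8aS)-7-({[tert-butyl(diphenyl)silyl]oxy}methyl)-2-({2-[(4S)-2,2-dimethyl-1,3-dioxolan-4-yl]prop-2-enoyl}oxy)-4-methylidene-1,2,3,4,4a,5,6,8a-octahydronaphthalen-1-yl]prop-2-enoic acid | C=C(C(=O)O)[C@@H]1[C@H]2C=C(CO[Si](c3ccccc3)(c3ccccc3)C(C)(C)C)CC[C@@H]2C(=C)C[C@H]1OC(=O)C(=C)[C@H]4COC(C)(C)O4 | intermediate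
30 | 2-[(1S,2R,4aS,8aS)-2-({2-[(4S)-2,2-dimethyl-1,3-dioxolan-4-yl]prop-2-enoyl}oxy)-7-(hydroxymethyl)-4-methylidene-1,2,3,4,4a,5,6,8a-octahydronaphthalen-1-yl]prop-2-enoic acid | C=C(C(=O)O)[C@@H]1[C@H]2C=C(CO)CC[C@@H]2C(=C)C[C@H]1OC(=O)C(=C)[C@H]3COC(C)(C)O3 | intermediate
31 | 2-[(1S,2R,4aS,8aS)-2-{[(3S)-3,4-dihydroxy-2-methylidenebutanoyl]oxy}-7-(hydroxymethyl)-4-methylidene-1,2,3,4,4a,5,6,8a-octahydronaphthalen-1-yl]prop-2-enoic acid | C=C(C(=O)O)[C@@H]1[C@H]2C=C(CO)CC[C@@H]2C(=C)C[C@H]1OC(=O)C(=C)[C@H](O)CO | target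

**Totals**
Total step count: 18. Longest linear sequence: 15 steps (from 5 through 8 to 31: steps 2, 3, 4, 5, 6, 7, 8, 9, 10, 11, 12, 13, 16, 17, 18).

**Steps most likely to fail**

Step 5. What may go wrong: cycloaddition in the wrong orientation (the silyl-bearing terminus bonding to C4a), too slow a reaction of the hindered diene, or loss of the allylsilane by Lewis acid-promoted conjugate allylation of 4. The fallback sets out from 4 and returns at 11; it does not need diene 8. Copper-catalysed conjugate addition of CH2=CHMgBr to 4 with Me3SiCl trapping (CuBr·SMe2, THF, −78 °C), anti to the side chain, should give the silyl enol ether methyl 2-[(1R,2R)-2-ethenyl-4-(trimethylsilyloxy)cyclohex-3-en-1-yl]acetate F1. The acceptor 1-{[tert-butyl(diphenyl)silyl]oxy}but-3-en-2-one F3 is made from commercial but-3-ene-1,2-diol by silylation of the primary hydroxyl to 1-{[tert-butyl(diphenyl)silyl]oxy}but-3-en-2-ol F2 and Dess–Martin oxidation. TiCl4-mediated Mukaiyama–Michael addition of F1 to F3 (CH2Cl2, −78 °C), trans to the vinyl group, should give the diketone methyl 2-[(1R,2R,3S)-3-(4-{[tert-butyl(diphenyl)silyl]oxy}-3-oxobutyl)-2-ethenyl-4-oxocyclohexyl]acetate F4. Wittig methylenation with one equivalent of Ph3P=CH2 at the unhindered side-chain ketone gives methyl 2-[(1R,2R,3S)-3-[3-({[tert-butyl(diphenyl)silyl]oxy}methyl)but-3-en-1-yl]-2-ethenyl-4-oxocyclohexyl]acetate F5. Ring-closing metathesis with the second-generation Grubbs catalyst (CH2Cl2, 40 °C) then closes the same ring and gives 11 directly as the trans-fused ketone.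

Step 13. What may go wrong: hydride delivery to the exocyclic allyl terminus (giving the endocyclic trisubstituted alkene), conjugate reduction of the acrylate, or β-hydride elimination of the allyl-palladium intermediate to a diene. The fallback sets out from 16 and returns at 21; it opens the epoxide before the methylene groups are in place. SmI2 (THF/MeOH, −90 °C) should cleave the Cα–O bond of the epoxy ketone to give the β-hydroxy ketone methyl 2-[(1R,2R,4aS,8aR)-7-({[tert-butyl(diphenyl)silyl]oxy}methyl)-2-hydroxy-4-oxo-1,2,3,4,4a,5,6,8a-octahydronaphthalen-1-yl]acetate F6. Et3SiOTf/2,6-lutidine gives its triethylsilyl ether F7. Methylenation with Zn/CH2Br2/TiCl4, which avoids β-elimination, gives methyl 2-[(1R,2R,4aS,8aS)-7-({[tert-butyl(diphenyl)silyl]oxy}methyl)-4-methylidene-2-(triethylsilyloxy)-1,2,3,4,4a,5,6,8a-octahydronaphthalen-1-yl]acetate F8. The α-methylenation of step 12, through the Mannich base F9 and its methiodide F10, gives the acrylate methyl 2-[(1S,2R,4aS,8aS)-7-({[tert-butyl(diphenyl)silyl]oxy}methyl)-4-methylidene-2-(triethylsilyloxy)-1,2,3,4,4a,5,6,8a-octahydronaphthalen-1-yl]prop-2-enoate F11. HF·pyridine (pyridine, THF, 0 °C) removes the triethylsilyl group and gives 21.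

Step 17. What may go wrong: competing hydrolysis of the C2 ester or loss of the side-chain acyl group during cleavage of the methyl ester. The fallback sets out from 21 and returns at 29; it exchanges the methyl ester for an allyl ester before the coupling. LiOH (THF/H2O, 0 °C) converts 21 into the hydroxy acid 2-[(1S,2R,4aS,8aS)-7-({[tert-butyl(diphenyl)silyl]oxy}methyl)-2-hydroxy-4-methylidene-1,2,3,4,4a,5,6,8a-octahydronaphthalen-1-yl]prop-2-enoic acid F12. Alkylation of its caesium salt (Cs2CO3, allyl bromide, DMF) gives the prop-2-en-1-yl ester F13. Esterification with 26 through 27, as in step 16, gives prop-2-en-1-yl 2-[(1S,2R,4aS,8aS)-7-({[tert-butyl(diphenyl)silyl]oxy}methyl)-2-({2-[(4S)-2,2-dimethyl-1,3-dioxolan-4-yl]prop-2-enoyl}oxy)-4-methylidene-1,2,3,4,4a,5,6,8a-octahydronaphthalen-1-yl]prop-2-enoate F14. Deallylation with Pd(PPh3)4 and morpholine (THF, rt) gives 29.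

Further compounds
F1 | step 5 | methyl 2-[(1R,2R)-2-ethenyl-4-(trimethylsilyloxy)cyclohex-3-en-1-yl]acetate | COC(=O)C[C@@H]1[C@@H](C=C)C=C(O[Si](C)(C)C)CC1
F2 | step 5 | 1-{[tert-butyl(diphenyl)silyl]oxy}but-3-en-2-ol (racemic) | C=CC(O)CO[Si](c1ccccc1)(c1ccccc1)C(C)(C)C
F3 | step 5 | 1-{[tert-butyl(diphenyl)silyl]oxy}but-3-en-2-one | C=CC(=O)CO[Si](c1ccccc1)(c1ccccc1)C(C)(C)C
F4 | step 5 | methyl 2-[(1R,2R,3S)-3-(4-{[tert-butyl(diphenyl)silyl]oxy}-3-oxobutyl)-2-ethenyl-4-oxocyclohexyl]acetate | COC(=O)C[C@@H]1[C@@H](C=C)[C@H](CCC(=O)CO[Si](c2ccccc2)(c2ccccc2)C(C)(C)C)C(=O)CC1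
F5 | step 5 | methyl 2-[(1R,2R,3S)-3-[3-({[tert-butyl(diphenyl)silyl]oxy}methyl)but-3-en-1-yl]-2-ethenyl-4-oxocyclohexyl]acetate | COC(=O)C[C@@H]1[C@@H](C=C)[C@H](CCC(=C)CO[Si](c2ccccc2)(c2ccccc2)C(C)(C)C)C(=O)CC1
F6 | step 13 | methyl 2-[(1R,2R,4aS,8aR)-7-({[tert-butyl(diphenyl)silyl]oxy}methyl)-2-hydroxy-4-oxo-1,2,3,4,4a,5,6,8a-octahydronaphthalen-1-yl]acetate | COC(=O)C[C@@H]1[C@H]2C=C(CO[Si](c3ccccc3)(c3ccccc3)C(C)(C)C)CC[C@@H]2C(=O)C[C@H]1O
F7 | step 13 | methyl 2-[(1R,2R,4aS,8aR)-7-({[tert-butyl(diphenyl)silyl]oxy}methyl)-4-oxo-2-(triethylsilyloxy)-1,2,3,4,4a,5,6,8a-octahydronaphthalen-1-yl]acetate | COC(=O)C[C@@H]1[C@H]2C=C(CO[Si](c3ccccc3)(c3ccccc3)C(C)(C)C)CC[C@@H]2C(=O)C[C@H]1O[Si](CC)(CC)CC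
F8 | step 13 | methyl 2-[(1R,2R,4aS,8aS)-7-({[tert-butyl(diphenyl)silyl]oxy}methyl)-4-methylidene-2-(triethylsilyloxy)-1,2,3,4,4a,5,6,8a-octahydronaphthalen-1-yl]acetate | COC(=O)C[C@@H]1[C@H]2C=C(CO[Si](c3ccccc3)(c3ccccc3)C(C)(C)C)CC[C@@H]2C(=C)C[C@H]1O[Si](CC)(CC)CC
F9 | step 13 | Mannich base of F8, methyl 3-(dimethylamino)-2-[ring system of F8]propanoate | CN(C)CC(C(=O)OC)[C@@H]1[C@H]2C=C(CO[Si](c3ccccc3)(c3ccccc3)C(C)(C)C)CC[C@@H]2C(=C)C[C@H]1O[Si](CC)(CC)CC
F10 | step 13 | trimethylammonium iodide (methiodide) of F9 | [I-].C[N+](C)(C)CC(C(=O)OC)[C@@H]1[C@H]2C=C(CO[Si](c3ccccc3)(c3ccccc3)C(C)(C)C)CC[C@@H]2C(=C)C[C@H]1O[Si](CC)(CC)CC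
F11 | step 13 | methyl 2-[(1S,2R,4aS,8aS)-7-({[tert-butyl(diphenyl)silyl]oxy}methyl)-4-methylidene-2-(triethylsilyloxy)-1,2,3,4,4a,5,6,8a-octahydronaphthalen-1-yl]prop-2-enoate | C=C(C(=O)OC)[C@@H]1[C@H]2C=C(CO[Si](c3ccccc3)(c3ccccc3)C(C)(C)C)CC[C@@H]2C(=C)C[C@H]1O[Si](CC)(CC)CC
F12 | step 17 | 2-[(1S,2R,4aS,8aS)-7-({[tert-butyl(diphenyl)silyl]oxy}methyl)-2-hydroxy-4-methylidene-1,2,3,4,4a,5,6,8a-octahydronaphthalen-1-yl]prop-2-enoic acid | C=C(C(=O)O)[C@@H]1[C@H]2C=C(CO[Si](c3ccccc3)(c3ccccc3)C(C)(C)C)CC[C@@H]2C(=C)C[C@H]1O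
F13 | step 17 | prop-2-en-1-yl 2-[(1S,2R,4aS,8aS)-7-({[tert-butyl(diphenyl)silyl]oxy}methyl)-2-hydroxy-4-methylidene-1,2,3,4,4a,5,6,8a-octahydronaphthalen-1-yl]prop-2-enoate | C=CCOC(=O)C(=C)[C@@H]1[C@H]2C=C(CO[Si](c3ccccc3)(c3ccccc3)C(C)(C)C)CC[C@@H]2C(=C)C[C@H]1O
F14 | step 17 | prop-2-en-1-yl 2-[(1S,2R,4aS,8aS)-7-({[tert-butyl(diphenyl)silyl]oxy}methyl)-2-({2-[(4S)-2,2-dimethyl-1,3-dioxolan-4-yl]prop-2-enoyl}oxy)-4-methylidene-1,2,3,4,4a,5,6,8a-octahydronaphthalen-1-yl]prop-2-enoate | C=CCOC(=O)C(=C)[C@@H]1[C@H]2C=C(CO[Si](c3ccccc3)(c3ccccc3)C(C)(C)C)CC[C@@H]2C(=C)C[C@H]1OC(=O)C(=C)[C@H]4COC(C)(C)O4
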